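**Retrosynthetic overview**
1. Target 32 ⇐ global acidolysis of 31 ⇐ tertiary inter-ring ester, disconnected into ring A acid chloride 30 and the lithium alkoxide of ring B alcohol 18.
2. 18 and 26 ⇐ 5-O-acylation of the 3,4-O-isopropylidene-L-quinate esters 17 and 25 with MOM-protected caffeic acid 9 (the benzene rings are bought with caffeic acid).
3. 17 / 25 ⇐ acetonide shift ⇐ C3 ketone reduction ⇐ decarboxylation ⇐ cyclohexane ring closed by an intramolecular aldol (C1–C2 bond) of the α-keto ester/β-keto ester 13 / 21.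
4. 13 / 21 ⇐ triflate 3 (C4 and C5 from L-tartrate) + a 1,3-dithiane-2-carboxylate (C1 and the carboxyl) + allyl acetate (C2).
5. Ring order: ring B is closed in step 10 and ring A in step 18, in parallel branches; the two rings are joined in step 26.

Assumption: the SMILES is taken literally; both cyclohexane units are then L-quinic (ent-quinic) acid units, the mirror image of natural D-(−)-quinic acid, so the rings are built from L-(+)-tartaric acid and not from commercial (−)-quinic acid.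
Convention: quinic acid numbering is used (C1 carries OH and the carboxyl; 3-OH and 4-OH are cis to 1-OH; 5-OH is trans to 1-OH and cis to the carboxyl). "L-quinate" means the enantiomer of natural D-(−)-quinate.

**Common building blocks**

Step 1
Reactants: 1 dimethyl (4R,5R)-2,2-dimethyl-1,3-dioxolane-4,5-dicarboxylate (dimethyl 2,3-O-isopropylidene-L-tartrate)
Product: 2 methyl (4R,5S)-5-(hydroxymethyl)-2,2-dimethyl-1,3-dioxolane-4-carboxylate
Conditions: NaBH4 (0.6 equiv), MeOH, 0 °C; chromatography (diol and recovered 1 recycled)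
Reagents that add atoms: none
Why: Statistical desymmetrising ester reduction: one of the two homotopic, α-alkoxy-activated esters of the C2-symmetric diester is reduced by borohydride, and neither stereocentre is touched.

Step 2
Reactants: 2 methyl (4R,5S)-5-(hydroxymethyl)-2,2-dimethyl-1,3-dioxolane-4-carboxylate
Product: 3 methyl (4R,5S)-2,2-dimethyl-5-{[(trifluoromethanesulfonyl)oxy]methyl}-1,3-dioxolane-4-carboxylate
Conditions: Tf2O, 2,6-lutidine, CH2Cl2, −78 °C; cold aqueous wash, used at once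
Reagents that add atoms: trifluoromethanesulfonic anhydride, O=S(=O)(OS(=O)(=O)C(F)(F)F)C(F)(F)F
Why: O-Sulfonylation of the primary alcohol gives a reactive alkylating agent, and the trans-dioxolane keeps the ester from participating.

Step 3
Reactants: 4 1,3-dithiane-2-carboxylic acid
Product: 5 tert-butyl 1,3-dithiane-2-carboxylate
Conditions: isobutylene, H2SO4 (cat.), CH2Cl2, sealed vessel, rt
Reagents that add atoms: 2-methylpropene, CC(C)=C
Why: Acid-catalysed addition of the carboxylic acid to isobutylene (tert-butyl ester formation); the thioacetal is inert to it.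

Step 4
Reactants: 4 1,3-dithiane-2-carboxylic acid
Product: 6 2-(trimethylsilyl)ethyl 1,3-dithiane-2-carboxylate
Conditions: Me3SiCH2CH2OH, EDC·HCl, DMAP (cat.), CH2Cl2, 0 °C → rt
Reagents that add atoms: 2-(trimethylsilyl)ethanol, C[Si](C)(C)CCO
Why: Steglich esterification of an unhindered acid with a primary alcohol.

Step 5
Reactants: 7 caffeic acid
Product: 8 methoxymethyl (E)-3-[3,4-bis(methoxymethoxy)phenyl]prop-2-enoate
Conditions: MOMCl (3.6 equiv), i-Pr2NEt, CH2Cl2, 0 °C → rt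
Reagents that add atoms: chloromethyl methyl ether, COCCl
Why: O-Alkylation of both phenols and the carboxylate with the reactive α-chloro ether leaves the E-alkene untouched.

Step 6
Reactants: 8 methoxymethyl (E)-3-[3,4-bis(methoxymethoxy)phenyl]prop-2-enoate
Product: 9 (E)-3-[3,4-bis(methoxymethoxy)phenyl]prop-2-enoic acid
Conditions: LiOH, THF/H2O, 0 °C → rt; then AcOH to pH 5
Reagents that add atoms: lithium hydroxide, [Li+].[OH-]
Why: Saponification cleaves only the acetal ester, since aryl MOM ethers are stable to base.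

**Ring B branch (tert-butyl ester)**

Step 7
Reactants: 3 methyl (4R,5S)-2,2-dimethyl-5-{[(trifluoromethanesulfonyl)oxy]methyl}-1,3-dioxolane-4-carboxylate; 5 tert-butyl 1,3-dithiane-2-carboxylate
Product: 10 tert-butyl 2-{[(4S,5R)-5-(methoxycarbonyl)-2,2-dimethyl-1,3-dioxolan-4-yl]methyl}-1,3-dithiane-2-carboxylate
Conditions: 5, NaN(SiMe3)2, THF, −78 °C; then 3, −78 → 0 °C
Reagents that add atoms: none
Why: SN2 alkylation of the sulfur-stabilised ester enolate (a glyoxylate acyl-anion equivalent, Corey–Seebach-type umpolung) by the primary triflate; the stereocentres are not involved.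

Step 8
Reactants: 10 tert-butyl 2-{[(4S,5R)-5-(methoxycarbonyl)-2,2-dimethyl-1,3-dioxolan-4-yl]methyl}-1,3-dithiane-2-carboxylate; 11 allyl acetate
Product: 12 tert-butyl 2-({(4S,5R)-2,2-dimethyl-5-[3-oxo-3-(prop-2-en-1-yloxy)propanoyl]-1,3-dioxolan-4-yl}methyl)-1,3-dithiane-2-carboxylate
Conditions: 11 (3.2 equiv), LiN(i-Pr)2 (3.1 equiv), THF, −78 °C; then 10, −78 → −45 °C; aq NH4Cl
Reagents that add atoms: none
Why: Crossed Claisen condensation: the ester enolate attacks the unhindered α-alkoxy methyl ester and not the neopentyl-type dithiane tert-butyl ester, and the product is protected in the flask as its enolate.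

Step 9
Reactants: 12 tert-butyl 2-({(4S,5R)-2,2-dimethyl-5-[3-oxo-3-(prop-2-en-1-yloxy)propanoyl]-1,3-dioxolan-4-yl}methyl)-1,3-dithiane-2-carboxylate
Product: 13 tert-butyl 3-{(4S,5R)-2,2-dimethyl-5-[3-oxo-3-(prop-2-en-1-yloxy)propanoyl]-1,3-dioxolan-4-yl}-2-oxopropanoate
Conditions: PhI(O2CCF3)2 (1.5 equiv), NaHCO3, MeCN/H2O (9:1), 0 °C, 15 min; used promptly
Reagents that add atoms: water, O
Why: Oxidative dithioacetal hydrolysis with a hypervalent iodine reagent: sulfur is oxidised much faster than the alkene or the mostly ketonic β-keto ester, and the buffer protects the acetonide.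

Step 10
Reactants: 13 tert-butyl 3-{(4S,5R)-2,2-dimethyl-5-[3-oxo-3-(prop-2-en-1-yloxy)propanoyl]-1,3-dioxolan-4-yl}-2-oxopropanoate
Product: 14 tert-butyl 2-(allyloxycarbonyl)-4,5-O-isopropylidene-3-dehydro-L-quinate (C2 epimers and enol)
Conditions: MgBr2·OEt2 (1.2 equiv), Et3N (2 equiv), CH2Cl2, −20 → 0 °C; pH 7 buffer
Reagents that add atoms: none
Why: Intramolecular aldol addition (6-enolendo-exo-trig): the magnesium-chelated β-keto ester enolate (C2) adds to the α-keto ester carbonyl (C1) through a chair held by the trans-fused dioxolane, with CO2t-Bu equatorial and the carbonyl oxygen axial on the same magnesium, which sets C1 with 1-OH cis to O-4 and trans to O-5 (C2 is epimerisable and is removed in step 11).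

Step 11
Reactants: 14 tert-butyl 2-(allyloxycarbonyl)-4,5-O-isopropylidene-3-dehydro-L-quinate
Product: 15 tert-butyl 4,5-O-isopropylidene-3-dehydro-L-quinate
Conditions: Pd(OAc)2 (5 mol %), PPh3 (20 mol %), HCO2H, Et3N, THF, 25–40 °C
Reagents that add atoms: none
Why: Tsuji deallylation–decarboxylation: zerovalent palladium formed in the flask ionises the allyl ester, formate reduces the allyl unit to propene, and the β-keto acid loses CO2 under near-neutral conditions that spare the β-hydroxy ketone and C1.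

Step 12
Reactants: 15 tert-butyl 4,5-O-isopropylidene-3-dehydro-L-quinate
Product: 16 tert-butyl 4,5-O-isopropylidene-L-quinate
Conditions: LiBH(s-Bu)3 (L-Selectride, 2.2 equiv), THF, −78 °C; AcOH quench at −78 °C
Reagents that add atoms: none
Why: Diastereoselective ketone reduction: the bulky hydride attacks C3 from the equatorial side, away from the axial 1-OH of the rigid trans-fused chair, giving the axial 3-OH cis to 1-OH and O-4.

Step 13
Reactants: 16 tert-butyl 4,5-O-isopropylidene-L-quinate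
Product: 17 tert-butyl 3,4-O-isopropylidene-L-quinate
Conditions: camphorsulfonic acid (10 mol %), acetone/2,2-dimethoxypropane, rt; Et3N quench
Reagents that add atoms: none
Why: Acid-catalysed acetal equilibration under thermodynamic control moves the strained trans-fused 4,5-acetonide to the cis-fused 3,4-position and frees the 5-OH without touching a stereocentre.

Step 14
Reactants: 17 tert-butyl 3,4-O-isopropylidene-L-quinate; 9 (E)-3-[3,4-bis(methoxymethoxy)phenyl]prop-2-enoic acid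
Product: 18 tert-butyl 5-O-[(E)-3,4-bis(methoxymethoxy)cinnamoyl]-3,4-O-isopropylidene-L-quinate
Conditions: EDC·HCl, DMAP, CH2Cl2, 0 °C → rt
Reagents that add atoms: none
Why: Steglich esterification acylates the secondary 5-OH in preference to the tertiary, ester-deactivated 1-OH.

**Ring A branch (2-(trimethylsilyl)ethyl ester)**

Step 15
Reactants: 3 methyl (4R,5S)-2,2-dimethyl-5-{[(trifluoromethanesulfonyl)oxy]methyl}-1,3-dioxolane-4-carboxylate; 6 2-(trimethylsilyl)ethyl 1,3-dithiane-2-carboxylate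
Product: 19 2-(trimethylsilyl)ethyl 2-{[(4S,5R)-5-(methoxycarbonyl)-2,2-dimethyl-1,3-dioxolan-4-yl]methyl}-1,3-dithiane-2-carboxylate
Conditions: 6, NaN(SiMe3)2, THF, −78 °C; then 3, −78 → 0 °C
Reagents that add atoms: none
Why: The same SN2 alkylation of a dithiane-stabilised ester enolate as in step 7; the silylethyl ester is stable to non-fluoride bases.

Step 16
Reactants: 19 2-(trimethylsilyl)ethyl 2-{[(4S,5R)-5-(methoxycarbonyl)-2,2-dimethyl-1,3-dioxolan-4-yl]methyl}-1,3-dithiane-2-carboxylate; 11 allyl acetate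
Product: 20 2-(trimethylsilyl)ethyl 2-({(4S,5R)-2,2-dimethyl-5-[3-oxo-3-(prop-2-en-1-yloxy)propanoyl]-1,3-dioxolan-4-yl}methyl)-1,3-dithiane-2-carboxylate
Conditions: 11 (3.2 equiv), LiN(i-Pr)2 (3.1 equiv), THF, −78 °C; then 19, −78 → −45 °C; aq NH4Cl
Reagents that add atoms: none
Why: Crossed Claisen condensation at the methyl ester, as in step 8; the α,α-dithio ester is too hindered to compete.

Step 17
Reactants: 20 2-(trimethylsilyl)ethyl 2-({(4S,5R)-2,2-dimethyl-5-[3-oxo-3-(prop-2-en-1-yloxy)propanoyl]-1,3-dioxolan-4-yl}methyl)-1,3-dithiane-2-carboxylate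
Product: 21 2-(trimethylsilyl)ethyl 3-{(4S,5R)-2,2-dimethyl-5-[3-oxo-3-(prop-2-en-1-yloxy)propanoyl]-1,3-dioxolan-4-yl}-2-oxopropanoate
Conditions: PhI(O2CCF3)2 (1.5 equiv), NaHCO3, MeCN/H2O (9:1), 0 °C, 15 min; used promptly
Reagents that add atoms: water, O
Why: Oxidative dithioacetal hydrolysis, as in step 9.

Step 18
Reactants: 21 2-(trimethylsilyl)ethyl 3-{(4S,5R)-2,2-dimethyl-5-[3-oxo-3-(prop-2-en-1-yloxy)propanoyl]-1,3-dioxolan-4-yl}-2-oxopropanoate
Product: 22 2-(trimethylsilyl)ethyl 2-(allyloxycarbonyl)-4,5-O-isopropylidene-3-dehydro-L-quinate (C2 epimers and enol)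
Conditions: MgBr2·OEt2 (1.2 equiv), Et3N (2 equiv), CH2Cl2, −20 → 0 °C; pH 7 buffer
Reagents that add atoms: none
Why: The same magnesium-templated intramolecular aldol addition as in step 10 closes ring A and sets C1 (ester equatorial, 1-OH axial, cis to O-4 and trans to O-5).

Step 19
Reactants: 22 2-(trimethylsilyl)ethyl 2-(allyloxycarbonyl)-4,5-O-isopropylidene-3-dehydro-L-quinate
Product: 23 2-(trimethylsilyl)ethyl 4,5-O-isopropylidene-3-dehydro-L-quinate
Conditions: Pd(OAc)2 (5 mol %), PPh3 (20 mol %), HCO2H, Et3N, THF, 25–40 °C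
Reagents that add atoms: none
Why: Tsuji deallylation–decarboxylation, as in step 11; the silylethyl ester is inert to palladium.

Step 20
Reactants: 23 2-(trimethylsilyl)ethyl 4,5-O-isopropylidene-3-dehydro-L-quinate
Product: 24 2-(trimethylsilyl)ethyl 4,5-O-isopropylidene-L-quinate
Conditions: LiBH(s-Bu)3 (L-Selectride, 2.2 equiv), THF, −78 °C; AcOH quench at −78 °C
Reagents that add atoms: none
Why: Equatorial hydride delivery by the bulky borohydride, as in step 12, gives the axial 3-OH cis to 1-OH and O-4.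

Step 21
Reactants: 24 2-(trimethylsilyl)ethyl 4,5-O-isopropylidene-L-quinate
Product: 25 2-(trimethylsilyl)ethyl 3,4-O-isopropylidene-L-quinate
Conditions: camphorsulfonic acid (10 mol %), acetone/2,2-dimethoxypropane, rt; Et3N quench
Reagents that add atoms: none
Why: Thermodynamic acetal equilibration from the trans-4,5- to the cis-3,4-acetonide, as in step 13.

Step 22
Reactants: 25 2-(trimethylsilyl)ethyl 3,4-O-isopropylidene-L-quinate; 9 (E)-3-[3,4-bis(methoxymethoxy)phenyl]prop-2-enoic acid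
Product: 26 2-(trimethylsilyl)ethyl 5-O-[(E)-3,4-bis(methoxymethoxy)cinnamoyl]-3,4-O-isopropylidene-L-quinate
Conditions: EDC·HCl, DMAP, CH2Cl2, 0 °C → rt
Reagents that add atoms: none
Why: Steglich esterification of the secondary 5-OH, as in step 14.

Step 23
Reactants: 26 2-(trimethylsilyl)ethyl 5-O-[(E)-3,4-bis(methoxymethoxy)cinnamoyl]-3,4-O-isopropylidene-L-quinate
Product: 27 5-O-[(E)-3,4-bis(methoxymethoxy)cinnamoyl]-3,4-O-isopropylidene-L-quinic acid
Conditions: Bu4NF (2.5 equiv), THF, 0 °C → rt; AcOH quench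
Reagents that add atoms: none
Why: Fluoride-induced β-fragmentation of the 2-(trimethylsilyl)ethyl ester releases the acid without hydrolytic conditions, so the cinnamate ester, acetonide and MOM ethers stay.

Step 24
Reactants: 27 5-O-[(E)-3,4-bis(methoxymethoxy)cinnamoyl]-3,4-O-isopropylidene-L-quinic acid
Product: 29 5-O-[(E)-3,4-bis(methoxymethoxy)cinnamoyl]-3,4-O-isopropylidene-1-O-triethylsilyl-L-quinic acid, via triethylsilyl ester 28 (not isolated)
Conditions: Et3SiOTf (2.5 equiv), 2,6-lutidine, CH2Cl2, −78 → 0 °C; then THF/H2O/AcOH, rt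
Reagents that add atoms: triethylsilyl trifluoromethanesulfonate, CC[Si](CC)(CC)OS(=O)(=O)C(F)(F)F
Why: Persilylation of the hydroxy acid followed by selective hydrolysis of the labile silyl ester protects the tertiary 1-OH; at low temperature with a hindered base the acetonide and aryl MOM ethers are not attacked.

Step 25
Reactants: 29 5-O-[(E)-3,4-bis(methoxymethoxy)cinnamoyl]-3,4-O-isopropylidene-1-O-triethylsilyl-L-quinic acid
Product: 30 5-O-[(E)-3,4-bis(methoxymethoxy)cinnamoyl]-3,4-O-isopropylidene-1-O-triethylsilyl-L-quinoyl chloride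
Conditions: 1-chloro-N,N,2-trimethylprop-1-en-1-amine (Ghosez reagent), CH2Cl2, 0 °C → rt; evaporated and used crude
Reagents that add atoms: 1-chloro-N,N,2-trimethylprop-1-en-1-amine, CC(C)=C(Cl)N(C)C
Why: Acid chloride formation with an α-chloroenamine is neutral (no HCl), so the silyl ether, acetonide and MOM ethers survive.

**Union and deprotection**

Step 26
Reactants: 18 tert-butyl 5-O-[(E)-3,4-bis(methoxymethoxy)cinnamoyl]-3,4-O-isopropylidene-L-quinate; 30 5-O-[(E)-3,4-bis(methoxymethoxy)cinnamoyl]-3,4-O-isopropylidene-1-O-triethylsilyl-L-quinoyl chloride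
Product: 31 tert-butyl 1-O-{5-O-[(E)-3,4-bis(methoxymethoxy)cinnamoyl]-3,4-O-isopropylidene-1-O-triethylsilyl-L-quinoyl}-5-O-[(E)-3,4-bis(methoxymethoxy)cinnamoyl]-3,4-O-isopropylidene-L-quinate
Conditions: 18, LiN(SiMe3)2 (1.05 equiv), THF, −78 °C; then 30, −78 → 0 °C
Reagents that add atoms: none
Why: Acylation of a lithium tert-alkoxide by an acid chloride, the classical route to hindered tertiary esters; the quaternary α-silyloxy acid chloride cannot form a ketene and neither partner can epimerise.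

Step 27
Reactants: 31 tert-butyl 1-O-{5-O-[(E)-3,4-bis(methoxymethoxy)cinnamoyl]-3,4-O-isopropylidene-1-O-triethylsilyl-L-quinoyl}-5-O-[(E)-3,4-bis(methoxymethoxy)cinnamoyl]-3,4-O-isopropylidene-L-quinate
Product: 32 1-O-(5-O-caffeoyl-L-quinoyl)-5-O-caffeoyl-L-quinic acid (CNP0107948.2)
Conditions: CF3CO2H/H2O (9:1), 0 °C → rt; evaporation; reversed-phase HPLC
Reagents that add atoms: none
Why: Global acidolysis removes the tert-butyl ester, both acetonides, the silyl ether and the four aryl MOM ethers, while the cinnamate esters and the tertiary inter-ring ester (whose ionisation would need an α-carbonyl cation) survive.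

**Compound list**
1 | dimethyl (4R,5R)-2,2-dimethyl-1,3-dioxolane-4,5-dicarboxylate | COC(=O)[C@@H]1OC(C)(C)O[C@H]1C(=O)OC | starting material
2 | methyl (4R,5S)-5-(hydroxymethyl)-2,2-dimethyl-1,3-dioxolane-4-carboxylate | COC(=O)[C@@H]1OC(C)(C)O[C@H]1CO | intermediate
3 | methyl (4R,5S)-2,2-dimethyl-5-{[(trifluoromethanesulfonyl)oxy]methyl}-1,3-dioxolane-4-carboxylate | COC(=O)[C@@H]1OC(C)(C)O[C@H]1COS(=O)(=O)C(F)(F)F | intermediate
4 | 1,3-dithiane-2-carboxylic acid | OC(=O)C1SCCCS1 | starting material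
5 | tert-butyl 1,3-dithiane-2-carboxylate | CC(C)(C)OC(=O)C1SCCCS1 | intermediate
6 | 2-(trimethylsilyl)ethyl 1,3-dithiane-2-carboxylate | C[Si](C)(C)CCOC(=O)C1SCCCS1 | intermediate
7 | caffeic acid | OC(=O)/C=C/c1ccc(O)c(O)c1 | starting material
8 | methoxymethyl (E)-3-[3,4-bis(methoxymethoxy)phenyl]prop-2-enoate | COCOC(=O)/C=C/c1ccc(OCOC)c(OCOC)c1 | intermediate
9 | (E)-3-[3,4-bis(methoxymethoxy)phenyl]prop-2-enoic acid | OC(=O)/C=C/c1ccc(OCOC)c(OCOC)c1 | intermediate
10 | tert-butyl 2-{[(4S,5R)-5-(methoxycarbonyl)-2,2-dimethyl-1,3-dioxolan-4-yl]methyl}-1,3-dithiane-2-carboxylate | COC(=O)[C@@H]1OC(C)(C)O[C@H]1CC2(C(=O)OC(C)(C)C)SCCCS2 | intermediate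
11 | allyl acetate (prop-2-en-1-yl acetate) | CC(=O)OCC=C | starting material
12 | tert-butyl 2-({(4S,5R)-2,2-dimethyl-5-[3-oxo-3-(prop-2-en-1-yloxy)propanoyl]-1,3-dioxolan-4-yl}methyl)-1,3-dithiane-2-carboxylate | C=CCOC(=O)CC(=O)[C@@H]1OC(C)(C)O[C@H]1CC2(C(=O)OC(C)(C)C)SCCCS2 | intermediate
13 | tert-butyl 3-{(4S,5R)-2,2-dimethyl-5-[3-oxo-3-(prop-2-en-1-yloxy)propanoyl]-1,3-dioxolan-4-yl}-2-oxopropanoate | C=CCOC(=O)CC(=O)[C@@H]1OC(C)(C)O[C@H]1CC(=O)C(=O)OC(C)(C)C | intermediate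
14 | tert-butyl 2-(allyloxycarbonyl)-4,5-O-isopropylidene-3-dehydro-L-quinate (C2 unassigned: epimers and enol) | O[C@@]1(C(=O)OC(C)(C)C)C[C@@H]2OC(C)(C)O[C@H]2C(=O)C1C(=O)OCC=C | intermediate
15 | tert-butyl 4,5-O-isopropylidene-3-dehydro-L-quinate | O[C@@]1(C(=O)OC(C)(C)C)C[C@@H]2OC(C)(C)O[C@H]2C(=O)C1 | intermediate
16 | tert-butyl 4,5-O-isopropylidene-L-quinate | O[C@@]1(C(=O)OC(C)(C)C)C[C@@H]2OC(C)(C)O[C@H]2[C@@H](O)C1 | intermediate
17 | tert-butyl 3,4-O-isopropylidene-L-quinate | O[C@@]1(C(=O)OC(C)(C)C)C[C@H](O)[C@H]2OC(C)(C)O[C@H]2C1 | intermediate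
18 | tert-butyl 5-O-[(E)-3,4-bis(methoxymethoxy)cinnamoyl]-3,4-O-isopropylidene-L-quinate | O[C@@]1(C(=O)OC(C)(C)C)C[C@H](OC(=O)/C=C/c3ccc(OCOC)c(OCOC)c3)[C@H]2OC(C)(C)O[C@H]2C1 | intermediate
19 | 2-(trimethylsilyl)ethyl 2-{[(4S,5R)-5-(methoxycarbonyl)-2,2-dimethyl-1,3-dioxolan-4-yl]methyl}-1,3-dithiane-2-carboxylate | COC(=O)[C@@H]1OC(C)(C)O[C@H]1CC2(C(=O)OCC[Si](C)(C)C)SCCCS2 | intermediate
20 | 2-(trimethylsilyl)ethyl 2-({(4S,5R)-2,2-dimethyl-5-[3-oxo-3-(prop-2-en-1-yloxy)propanoyl]-1,3-dioxolan-4-yl}methyl)-1,3-dithiane-2-carboxylate | C=CCOC(=O)CC(=O)[C@@H]1OC(C)(C)O[C@H]1CC2(C(=O)OCC[Si](C)(C)C)SCCCS2 | intermediate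
21 | 2-(trimethylsilyl)ethyl 3-{(4S,5R)-2,2-dimethyl-5-[3-oxo-3-(prop-2-en-1-yloxy)propanoyl]-1,3-dioxolan-4-yl}-2-oxopropanoate | C=CCOC(=O)CC(=O)[C@@H]1OC(C)(C)O[C@H]1CC(=O)C(=O)OCC[Si](C)(C)C | intermediate
22 | 2-(trimethylsilyl)ethyl 2-(allyloxycarbonyl)-4,5-O-isopropylidene-3-dehydro-L-quinate (C2 unassigned: epimers and enol) | O[C@@]1(C(=O)OCC[Si](C)(C)C)C[C@@H]2OC(C)(C)O[C@H]2C(=O)C1C(=O)OCC=C | intermediate
23 | 2-(trimethylsilyl)ethyl 4,5-O-isopropylidene-3-dehydro-L-quinate | O[C@@]1(C(=O)OCC[Si](C)(C)C)C[C@@H]2OC(C)(C)O[C@H]2C(=O)C1 | intermediate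
24 | 2-(trimethylsilyl)ethyl 4,5-O-isopropylidene-L-quinate | O[C@@]1(C(=O)OCC[Si](C)(C)C)C[C@@H]2OC(C)(C)O[C@H]2[C@@H](O)C1 | intermediate
25 | 2-(trimethylsilyl)ethyl 3,4-O-isopropylidene-L-quinate | O[C@@]1(C(=O)OCC[Si](C)(C)C)C[C@H](O)[C@H]2OC(C)(C)O[C@H]2C1 | intermediate
26 | 2-(trimethylsilyl)ethyl 5-O-[(E)-3,4-bis(methoxymethoxy)cinnamoyl]-3,4-O-isopropylidene-L-quinate | O[C@@]1(C(=O)OCC[Si](C)(C)C)C[C@H](OC(=O)/C=C/c3ccc(OCOC)c(OCOC)c3)[C@H]2OC(C)(C)O[C@H]2C1 | intermediate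
27 | 5-O-[(E)-3,4-bis(methoxymethoxy)cinnamoyl]-3,4-O-isopropylidene-L-quinic acid | O[C@@]1(C(=O)O)C[C@H](OC(=O)/C=C/c3ccc(OCOC)c(OCOC)c3)[C@H]2OC(C)(C)O[C@H]2C1 | intermediate
28 | triethylsilyl 5-O-[(E)-3,4-bis(methoxymethoxy)cinnamoyl]-3,4-O-isopropylidene-1-O-triethylsilyl-L-quinate | CC[Si](CC)(CC)O[C@@]1(C(=O)O[Si](CC)(CC)CC)C[C@H](OC(=O)/C=C/c3ccc(OCOC)c(OCOC)c3)[C@H]2OC(C)(C)O[C@H]2C1 | intermediate (not isolated)
29 | 5-O-[(E)-3,4-bis(methoxymethoxy)cinnamoyl]-3,4-O-isopropylidene-1-O-triethylsilyl-L-quinic acid | CC[Si](CC)(CC)O[C@@]1(C(=O)O)C[C@H](OC(=O)/C=C/c3ccc(OCOC)c(OCOC)c3)[C@H]2OC(C)(C)O[C@H]2C1 | intermediate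
30 | 5-O-[(E)-3,4-bis(methoxymethoxy)cinnamoyl]-3,4-O-isopropylidene-1-O-triethylsilyl-L-quinoyl chloride | CC[Si](CC)(CC)O[C@@]1(C(=O)Cl)C[C@H](OC(=O)/C=C/c3ccc(OCOC)c(OCOC)c3)[C@H]2OC(C)(C)O[C@H]2C1 | intermediate
31 | tert-butyl 1-O-{5-O-[(E)-3,4-bis(methoxymethoxy)cinnamoyl]-3,4-O-isopropylidene-1-O-triethylsilyl-L-quinoyl}-5-O-[(E)-3,4-bis(methoxymethoxy)cinnamoyl]-3,4-O-isopropylidene-L-quinate | CC[Si](CC)(CC)O[C@@]1(C(=O)O[C@@]4(C(=O)OC(C)(C)C)C[C@H](OC(=O)/C=C/c5ccc(OCOC)c(OCOC)c5)[C@H]6OC(C)(C)O[C@H]6C4)C[C@H](OC(=O)/C=C/c3ccc(OCOC)c(OCOC)c3)[C@H]2OC(C)(C)O[C@H]2C1 | intermediate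
32 | 1-O-(5-O-caffeoyl-L-quinoyl)-5-O-caffeoyl-L-quinic acid (CNP0107948.2) | O=C(/C=C/c1ccc(O)c(O)c1)O[C@H]1C[C@@](O)(C(=O)O[C@@]2(C(=O)O)C[C@H](OC(=O)/C=C/c3ccc(O)c(O)c3)[C@@H](O)[C@@H](O)C2)C[C@H](O)[C@@H]1O | target

**Step count and risks**
Total step count: 27. Longest linear sequence: 15 steps (1, 2, 15–27).

Most likely to fail, 1: step 9 (oxidative unmasking of the dithiane next to an oxidisable β-keto ester and an allyl group; step 17 is the same reaction on the other ester). The fallback sets out from 10 and unmasks the ketone before any 1,3-dicarbonyl exists. PhI(O2CCF3)2/NaHCO3 in aqueous MeCN gives methyl (4R,5S)-5-(3-tert-butoxy-2,3-dioxopropyl)-2,2-dimethyl-1,3-dioxolane-4-carboxylate F1. t-BuMe2SiOTf/Et3N in CH2Cl2 then masks the ketone as its silyl enol ether, methyl (4R,5S)-5-[3-tert-butoxy-2-(tert-butyldimethylsilyloxy)-3-oxoprop-1-en-1-yl]-2,2-dimethyl-1,3-dioxolane-4-carboxylate F2 (alkene geometry immaterial). The Claisen condensation with the lithium enolate of 11 (LiN(i-Pr)2, THF, −78 °C) gives tert-butyl 2-(tert-butyldimethylsilyloxy)-3-{(4S,5R)-2,2-dimethyl-5-[3-oxo-3-(prop-2-en-1-yloxy)propanoyl]-1,3-dioxolan-4-yl}prop-2-enoate F3. Et3N·3HF in THF removes the silyl group, and the route is rejoined at 13.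

Most likely to fail, 2: step 10 (the key aldol; the doubly activated adduct may dehydrate to the Knoevenagel product or give the wrong C1 epimer; step 18 is the same reaction). The fallback sets out from 12 and uses a simple methyl ketone donor under enamine catalysis. Tsuji deallylation–decarboxylation (Pd(OAc)2, PPh3, HCO2H, Et3N) gives tert-butyl 2-{[(4S,5R)-5-acetyl-2,2-dimethyl-1,3-dioxolan-4-yl]methyl}-1,3-dithiane-2-carboxylate F4. PhI(O2CCF3)2/NaHCO3 in aqueous MeCN unmasks it to tert-butyl 3-[(4S,5R)-5-acetyl-2,2-dimethyl-1,3-dioxolan-4-yl]-2-oxopropanoate F5. A proline-catalysed 6-enolendo aldol of the Hajos–Parrish type (L- or D-proline, whichever is matched, DMSO, rt) closes the ring through the methyl enamine, with the acid group of the catalyst holding the ketone oxygen axial, and the route is rejoined at 15.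

Most likely to fail, 3: step 26 (esterification of a tertiary alcohol with a quaternary acid chloride). The fallback sets out from 27 (with 30) and makes the acylation intramolecular. The free hydroxy acid 27 and 30 with pyridine and catalytic DMAP in CH2Cl2 first form the mixed anhydride at the unhindered carboxylate. The acyl group then shifts to the neighbouring tertiary oxygen through a five-membered cyclic intermediate and gives 1-O-{5-O-[(E)-3,4-bis(methoxymethoxy)cinnamoyl]-3,4-O-isopropylidene-1-O-triethylsilyl-L-quinoyl}-5-O-[(E)-3,4-bis(methoxymethoxy)cinnamoyl]-3,4-O-isopropylidene-L-quinic acid F6. The acidolysis of step 27 (CF3CO2H/H2O) then brings the route back at 32.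

**Further compounds**
F1 | step 9 | methyl (4R,5S)-5-(3-tert-butoxy-2,3-dioxopropyl)-2,2-dimethyl-1,3-dioxolane-4-carboxylate | COC(=O)[C@@H]1OC(C)(C)O[C@H]1CC(=O)C(=O)OC(C)(C)C
F2 | step 9 | methyl (4R,5S)-5-[3-tert-butoxy-2-(tert-butyldimethylsilyloxy)-3-oxoprop-1-en-1-yl]-2,2-dimethyl-1,3-dioxolane-4-carboxylate | COC(=O)[C@@H]1OC(C)(C)O[C@H]1C=C(O[Si](C)(C)C(C)(C)C)C(=O)OC(C)(C)C
F3 | step 9 | tert-butyl 2-(tert-butyldimethylsilyloxy)-3-{(4S,5R)-2,2-dimethyl-5-[3-oxo-3-(prop-2-en-1-yloxy)propanoyl]-1,3-dioxolan-4-yl}prop-2-enoate | C=CCOC(=O)CC(=O)[C@@H]1OC(C)(C)O[C@H]1C=C(O[Si](C)(C)C(C)(C)C)C(=O)OC(C)(C)C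
F4 | step 10 | tert-butyl 2-{[(4S,5R)-5-acetyl-2,2-dimethyl-1,3-dioxolan-4-yl]methyl}-1,3-dithiane-2-carboxylate | CC(=O)[C@@H]1OC(C)(C)O[C@H]1CC2(C(=O)OC(C)(C)C)SCCCS2
F5 | step 10 | tert-butyl 3-[(4S,5R)-5-acetyl-2,2-dimethyl-1,3-dioxolan-4-yl]-2-oxopropanoate | CC(=O)[C@@H]1OC(C)(C)O[C@H]1CC(=O)C(=O)OC(C)(C)C
F6 | step 26 | 1-O-{5-O-[(E)-3,4-bis(methoxymethoxy)cinnamoyl]-3,4-O-isopropylidene-1-O-triethylsilyl-L-quinoyl}-5-O-[(E)-3,4-bis(methoxymethoxy)cinnamoyl]-3,4-O-isopropylidene-L-quinic acid | CC[Si](CC)(CC)O[C@@]1(C(=O)O[C@@]4(C(=O)O)C[C@H](OC(=O)/C=C/c5ccc(OCOC)c(OCOC)c5)[C@H]6OC(C)(C)O[C@H]6C4)C[C@H](OC(=O)/C=C/c3ccc(OCOC)c(OCOC)c3)[C@H]2OC(C)(C)O[C@H]2C1
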